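Locants used throughout: decalin carbons C1–C10 (ring A = C1–C5 and C10; ring B = C5–C10), C11 = the benzylic carbon on C9. β is the face of the three ring methyl groups, α the face of H-10.

Remark on the chemistry: the target is taken in the protonation state drawn (free aryl hydrogen sulfate). It is released from its tetrabutylammonium salt on an acidic resin in the last operation and would be stored as a salt.

## Analysis of the target

Target 33 is a rearranged drimane: a trans-fused decalin with an exocyclic methylidene on C4 and, on the quaternary carbon C9, a methyl group and a benzylic methylene (C11) leading to a 1,2,3,5-tetrasubstituted benzene ring. The arene is a catechol in which the oxygen next to the C11 arm is a hydrogen sulfate ester and the other is a free phenol; a hydroxymethyl group sits para to the sulfate. There are four contiguous stereocentres, C5 (S), C10 (S), C9 (R) and C8 (S). The methyl groups on C5, C9 and C8 are all β, while H-10 and the C11 arm are α, so the C5 and C9 methyls are 1,3-diaxial across the trans ring fusion and the C8 and C9 methyls are cis. The aryl sulfate monoester is acid-labile but tolerates base and fluoride; the exocyclic alkene is lost on hydrogenation and migrates into the ring under acid; the para-oxygenated benzylic alcohol ionizes easily. The synthesis is hard for three reasons: two quaternary stereocentres (C5, C9) in a 1,3-relationship, a neopentyl C9–C11–aryl junction, and sulfation of the more hindered catechol oxygen in the presence of a primary alcohol. The strategy rests on the triad C8(H)(CH3)–C9(CH3)(C11)–C10(H) in ring B. Cis methyls on C8 and C9, with H-10 trans to the C9 methyl, are what (E)-2-methylbut-2-enal 6 leaves when it adds, formyl exo, across a 1-vinylcyclohexene. Ring B is therefore the Diels–Alder ring and C7–C8 and C9–C10 are the bonds to form.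

## Retrosynthetic reasoning

**33 back to 29.** The sulfate S–O bond and the two O–Si bonds are cut last. A sulfate monoester anion survives fluoride but not acid, so the final deprotection must be a desilylation (31 to 33 through 32). The sulfate must therefore be placed on the only free hydroxyl of a compound whose other two hydroxyls are silylated, phenol 29. The forward steps have to sulfonate a flanked phenol and then remove two silyl ethers without touching the sulfate or the methylidene.

**29 back to 24.** The flanked phenol is unmasked from methoxymethyl acetal 27. An acetal is chosen because this oxygen sits ortho to the aryllithium used earlier, where a silyl group would migrate to carbon, and because it can be removed without acid that would attack silyl ethers or alkene. The C11–H bond is traced to a C11–O bond: radical deoxygenation of xanthate 26, made from benzylic alcohol 24. A radical method is required because the molecule carries a second, para-oxygenated benzylic C–O bond that would not survive ionic hydrogenation or dissolving metal.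

**24 back to 17 and 22.** The C11–aryl bond is cut. Substitution at a neopentyl carbon by an aryl nucleophile is not realistic, whereas carbonyl addition tolerates the congestion; the non-enolizable aldehyde 17 and the aryllithium 23 from bromide 22 are the partners. C11 is the formyl carbon that the dienophile delivers, so no carbon has to be added or removed. Placing this coupling late keeps the arene and its benzylic C–O bond away from the hydrogenolysis used earlier.

**22 back to 18.** 5-Bromovanillin 18 has bromine where the decalin arm goes, both oxygens in place and a formyl group for the hydroxymethyl. Demethylation gives catechol 19; the phenol para to the formyl group and ortho to bromine is the more acidic and takes the acetal (20). Reduction (21) and double silylation complete the fragment.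

**17 back to 14.** The C4=CH2 bond is cut to ketone 14. Olefination of a ketone fixes the alkene position without any regiochemical competition. The C11 oxygen, held as a silyl ether through 15, is then released (16) and oxidized to the aldehyde.

**14 back to 11.** The C5 methyl is traced to a cyclopropane: first the C6–CH2 bond of 12 (hydrogenolysis in the forward sense), then both remaining cyclopropane bonds, back to allylic alcohol 11. Direct alkylation of a C4 enolate at C5 is set aside because it would come from the α-face, away from the axial C9 methyl, and give the cis-decalin. A C4 oxygen on the β side can instead carry a zinc carbenoid to the hindered face. The forward steps must cyclopropanate the β-face of C5=C6 and then cleave the least hindered cyclopropane bond.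

**11 back to 7.** These are functional-group changes only. The 4β-alcohol comes from enone 10 by axial hydride delivery, the enone from dioxolane 9, and the silyl ether from alcohol 8, which is the reduced form of Diels–Alder aldehyde 7. The aldehyde is stored as a silyl ether because it cannot pass the reductions of ring A.

**7 back to 5 and 6.** This is the central disconnection: C7–C8 and C9–C10 are cut, opening ring B to diene 5 and tiglic aldehyde 6. It removes three stereocentres and one ring at once and leaves a C4 oxygen and a C5=C6 alkene, which are the handles needed for the C5 methyl and the methylidene. The forward reaction needs "ortho" regiochemistry, formyl-exo topology and one enantioface.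

**5 back to 1.** The vinyl–C5 bond is cut (cross-coupling of alkenyl bromide 4), then the ketal (3) and the α-bromine, back to cyclohex-2-en-1-one 1. The precursor of the key step is three routine steps from a bulk chemical.

## Alternatives that were turned down

**Alternative 1:** The disconnection cuts C9–C10 and C4–C5 together, back to an acyclic dienyne that already carries the protected arene on C11 and the C8 methyl stereocentre. In the forward step an iron hydride (from a trivalent iron β-diketonate and an arylsilane) transfers a hydrogen atom to the 1,1-disubstituted alkene at C9. The tertiary C9 radical closes ring B 6-endo onto C10, the resulting C5 radical closes ring A 6-exo onto the alkyne, and the vinyl radical is reduced to the methylidene of A1.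
- For it: the route is convergent; both rings, both quaternary centres and the exocyclic alkene arise in one step with the arene in place; no late C11 coupling or deoxygenation is needed. On step economy it is clearly stronger, probably about half the length.
- Against it: C9, C10 and C5 are all set in that one step from the single C8 stereocentre. The planar C9 radical bears a methyl and an arylmethyl group of similar demand, so which becomes axial is poorly differentiated. Trans versus cis fusion depends on the conformation of a fast cascade. Hydrogen-atom transfer must select the 1,1-disubstituted alkene over the trisubstituted alkene and the alkyne, and early reduction or 1,5-hydrogen shifts from the benzylic position compete.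
- Comparison: the chosen strategy sets each relationship by a rule that can be argued atom by atom (suprafacial addition of an E dienophile, exo preference of an α-methyl enal, catalyst face selection). It pays for this with length.

**Alternative 2:** No ring bond is cut. The C9–CH3 and C5–CH3 bonds are traced to 1,2-shifts in a normal drimane (methyls on C10 and C4) that carries the arylmethyl arm on C9 and a tertiary alcohol on C8, a skeleton available from the chiral pool. In the forward step a boron trifluoride-type Lewis acid ionizes C8; hydride (C9 to C8), methyl (C10 to C9), hydride (C5 to C10) and methyl (C4 to C5) migrate in turn, and the C4 cation loses a proton from its remaining methyl to give A2.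
- For it: every carbon and the absolute configuration come from the chiral pool. The antiperiplanar shifts deliver exactly the 5β,8β,9β-trimethyl, 10α-H pattern. The route is very short. On stereochemistry and step count it is stronger than the chosen route.
- Against it: termination is not controlled. The C4 cation can lose a ring proton to give the more substituted endocyclic alkene, and the exocyclic alkene, once formed, can migrate under the same acid. The cascade can also stop at the C9 or C10 cation, and the arene, even acylated, can capture a cation through carbon or oxygen.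
- Comparison: the one feature that cannot be corrected afterwards, the position of the alkene, is left to a proton-loss competition. The chosen strategy fixes that position by olefination of a C4 ketone, using the same oxygen that served the diene and the methyl delivery.

**Alternative 3:** The disconnection cuts C5–C10 and C8–C9 together, back to an acyclic triene in which a silyloxy diene (C5=C6–C7=C8) and an (E)-2-methyl enal (C9=C10) are joined through C1–C4. In the forward step a dialkylaluminium chloride promotes an intramolecular [4+2] cycloaddition that closes rings A and B at once to give A3.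
- For it: the C5 quaternary methyl and the trans ring fusion are formed directly in the cycloaddition. This is a real advantage, because the chosen route has to solve the angular-methyl problem separately by directed cyclopropanation and hydrogenolysis. Intramolecularity also helps the congested bond formation.
- Against it: C8 emerges bearing oxygen instead of the methyl, so a secondary silyl ether next to a quaternary centre must later be replaced by a cis methyl group, which costs several steps and raises a new stereochemical problem. The C6=C7 alkene must be reduced. The linear precursor needs two defined trisubstituted alkenes, a geometrically defined silyl dienol ether and an enantioenriched C4 carbinol as the only source of absolute control. The fully substituted diene terminus C5 slows the cycloaddition.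
- Comparison: much of the risk sits in the long sequence before the key step. The chosen route reaches its cycloaddition precursor in three steps, receives C8 with its methyl from tiglic aldehyde, and takes absolute control from a catalyst.

Key step: step 4

## Route

Step 1
Reactants: 1 cyclohex-2-en-1-one
Product: 3 2-bromocyclohex-2-en-1-one, via 2,3-dibromocyclohexan-1-one 2 (not isolated)
Conditions: Br2, CH2Cl2, 0 °C; then Et3N, 0 °C → rt
Reagents that add atoms: bromine, BrBr
Why: Bromine addition to the enone followed by base-induced loss of HBr from the dibromide (the α-proton is the acidic one) is the standard α-bromination of a cyclic enone; no stereocentre remains.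

Step 2
Reactants: 3 2-bromocyclohex-2-en-1-one
Product: 4 6-bromo-1,4-dioxaspiro[4.5]dec-6-ene
Conditions: HOCH2CH2OH, p-TsOH·H2O (cat.), benzene, reflux, Dean–Stark trap
Reagents that add atoms: ethane-1,2-diol, OCCO
Why: Acid-catalysed ketalization with azeotropic removal of water; the vinylic bromine holds the alkene next to the ketal carbon, so no double-bond migration is expected.

Step 3
Reactants: 4 6-bromo-1,4-dioxaspiro[4.5]dec-6-ene
Product: 5 6-ethenyl-1,4-dioxaspiro[4.5]dec-6-ene
Conditions: 2-ethenyl-4,4,5,5-tetramethyl-1,3,2-dioxaborolane, PdCl2(dppf)·CH2Cl2 (3 mol %), K3PO4, 1,4-dioxane–H2O, 80 °C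
Reagents that add atoms: 2-ethenyl-4,4,5,5-tetramethyl-1,3,2-dioxaborolane, C=CB1OC(C)(C)C(C)(C)O1
Why: Suzuki–Miyaura coupling of an alkenyl bromide with a vinylboronic ester; the basic medium leaves the ketal intact, and the acid-sensitive diene should be filtered through basic alumina and used soon.

Step 4
Reactants: 5 6-ethenyl-1,4-dioxaspiro[4.5]dec-6-ene and 6 (E)-2-methylbut-2-enal
Product: 7 (4a'S,5'R,6'S)-5',6'-dimethyl-3',4',4a',5',6',7'-hexahydro-2'H-spiro[1,3-dioxolane-2,1'-naphthalene]-5'-carbaldehyde (C4 dioxolane; C5=C6; 10α-H; 9β-CH3 and 9α-CHO; 8β-CH3)
Conditions: (R)-3,3-diphenyl-1-(2-methylphenyl)tetrahydro-1H,3H-pyrrolo[1,2-c][1,3,2]oxazaborole (C24H24BNO, 20 mol %), HN(SO2CF3)2 (18 mol %), 6 (2–3 equiv), CH2Cl2, −78 → −40 °C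
Reagents that add atoms: none
Why: The N-protonated oxazaborolidine is a strong chiral boron Lewis acid that binds the formyl oxygen of 6 syn to the formyl hydrogen (which contacts the ring oxygen), holds the s-trans enal over the neighbouring phenyl group and so leaves one π-face open; the activated enal then adds to the s-cis diene of 5 in a concerted, asynchronous [4+2] cycloaddition in which C7–C8 bonding runs ahead of C9–C10 bonding. The closest known reaction type is the exo-selective, oxazaborolidinium-catalysed Diels–Alder reaction of α-substituted enals with carbon-substituted dienes, 1-vinylcycloalkenes among them. Ring B (C5–C10) closes by the intermolecular suprafacial union of the four diene carbons C10, C5, C6 and C7 with the dienophile carbons C8 and C9, leaving the C5=C6 alkene. C8 relative to C9 is controlled by the E geometry of 6, which is carried over suprafacially, so the two methyl groups end up cis. C10 relative to C9 is controlled by the exo preference of the formyl group of an α-methyl enal: the α-methyl lies endo, and because ring carbon C1 is the outside substituent of the diene terminus, H-10 falls cis to the formyl group and trans to the C9 methyl. The absolute configuration is controlled by the catalyst; the (R)-series catalyst is chosen because the binding model exposes the face of 6 that is Si at C2, the face required for (8S,9R,10S), and the mirror-image catalyst is equally available should the sense prove opposite. The "ortho" regiochemistry (formyl-bearing C9 to the substituted terminus C10) follows from the larger diene coefficient at the unsubstituted vinyl carbon C7, which bonds first to the β-carbon C8; the dioxolane sits on the internal diene carbon, where it favours the s-cis conformer without blocking a terminus, and a slight excess of oxazaborolidine over HN(SO2CF3)2 keeps free Brønsted acid away from the ketal.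

Step 5
Reactants: 7 Diels–Alder aldehyde
Product: 8 primary alcohol (9α-CH2OH; C4 dioxolane; C5=C6; 10α-H; 8β,9β-dimethyl)
Conditions: NaBH4, MeOH, 0 °C
Reagents that add atoms: none
Why: Borohydride reduction of a non-enolizable aldehyde; the ketal and the alkene are inert, and no stereocentre is touched.

Step 6
Reactants: 8 primary alcohol
Product: 9 triisopropylsilyl ether of 8 (9α-CH2OSi(i-Pr)3)
Conditions: i-Pr3SiCl, imidazole, DMAP (cat.), DMF, 40 °C
Reagents that add atoms: chlorotri(propan-2-yl)silane, CC(C)[Si](Cl)(C(C)C)C(C)C
Why: Silylation of a primary alcohol; a silyl ether without aryl groups is chosen because it must survive aqueous acid in step 7 and platinum-catalysed hydrogenation in acetic acid in step 10.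

Step 7
Reactants: 9 silyl ether ketal
Product: 10 enone (C4 ketone conjugated with C5=C6; 10α-H; 8β,9β-dimethyl; 9α-CH2OSi(i-Pr)3)
Conditions: 0.5 M aq. HCl, THF, rt
Reagents that add atoms: water, O
Why: Hydrolysis of an allylic dioxolane proceeds readily through an allyl-stabilized oxocarbenium ion and gives the conjugated enone directly; H-10 is not acidic (C10 is attached to the α-carbon), so the ring-fusion centre is not at risk, and the primary triisopropylsilyl ether tolerates dilute acid.

Step 8
Reactants: 10 enone
Product: 11 allylic alcohol (4β-OH, 4S; C5=C6; otherwise as 10)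
Conditions: NaBH4, CeCl3·7H2O, MeOH, −40 → 0 °C
Reagents that add atoms: none
Why: Luche 1,2-reduction; ring A is a chair with H-10 axial, so axial delivery of the small hydride comes from the α-face and places the hydroxyl equatorial on the β side, the side to which the methyl must later be delivered.

Step 9
Reactants: 11 allylic alcohol
Product: 12 cyclopropyl carbinol (5β,6β-methano bridge; 4β-OH; 10α-H; 8β,9β-dimethyl; 9α-CH2OSi(i-Pr)3)
Conditions: Et2Zn, CH2I2, CH2Cl2, 0 °C → rt
Reagents that add atoms: diiodomethane, ICI
Why: Hydroxyl-directed Simmons–Smith cyclopropanation; the zinc alkoxide of the 4β-oxygen, which lies slightly to the β side of the alkene plane, carries the carbenoid to that face in a cyclic transition state and should outrun undirected attack on the hindered trisubstituted alkene, so the new methylene (the future C5 methyl) should add cis to the oxygen and trans to H-10 despite the axial C9 methyl.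

Step 10
Reactants: 12 cyclopropyl carbinol
Product: 13 trans-decalinol (5β-CH3; 4β-OH; 10α-H; 8β,9β-dimethyl; 9α-CH2OSi(i-Pr)3)
Conditions: H2 (3 atm), PtO2, AcOH, rt
Reagents that add atoms: none
Why: Catalytic hydrogenolysis of a cyclopropane cleaves the least hindered bond, here C6–CH2 opposite the quaternary carbon, so the methylene stays on C5 as a methyl with the configuration fixed in step 9; no arene or benzylic C–O bond is yet present, which is why this step precedes the aryl coupling.

Step 11
Reactants: 13 trans-decalinol
Product: 14 C4 ketone (5β-CH3; 10α-H; 8β,9β-dimethyl; 9α-CH2OSi(i-Pr)3)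
Conditions: Dess–Martin periodinane, CH2Cl2, rt
Reagents that add atoms: none
Why: Dess–Martin oxidation of a hindered secondary alcohol under neutral conditions; the adjacent C5 is quaternary, so nothing can epimerize.

Step 12
Reactants: 14 C4 ketone
Product: 15 4-methylidene decalin silyl ether (exocyclic C4=CH2; 5β,8β,9β-trimethyl; 10α-H; 9α-CH2OSi(i-Pr)3)
Conditions: Ph3PCH3Br, KOt-Bu, toluene, 90 °C
Reagents that add atoms: methyltriphenylphosphonium bromide, C[P+](c1ccccc1)(c1ccccc1)c1ccccc1.[Br-]
Why: Wittig methylenation with the non-stabilized ylide at elevated temperature is the usual answer to a ketone flanked by a quaternary carbon; the alkene position is fixed by the carbonyl and no stereocentre is involved.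

Step 13
Reactants: 15 4-methylidene decalin silyl ether
Product: 16 primary alcohol (9α-CH2OH; exocyclic C4=CH2; 5β,8β,9β-trimethyl; 10α-H)
Conditions: n-Bu4NF, THF, rt → 40 °C
Reagents that add atoms: none
Why: Fluoride cleavage of the silyl ether; the alkene and the ring stereocentres are inert.

Step 14
Reactants: 16 primary alcohol
Product: 17 aldehyde (9α-CHO; exocyclic C4=CH2; 5β,8β,9β-trimethyl; 10α-H)
Conditions: Dess–Martin periodinane, CH2Cl2, 0 °C → rt
Reagents that add atoms: none
Why: Dess–Martin oxidation of a neopentyl primary alcohol; the aldehyde has a quaternary α-carbon and cannot epimerize or enolize.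

Step 15
Reactants: 18 3-bromo-4-hydroxy-5-methoxybenzaldehyde (5-bromovanillin)
Product: 19 3-bromo-4,5-dihydroxybenzaldehyde
Conditions: AlCl3, pyridine, CH2Cl2, reflux; then 2 M aq. HCl
Reagents that add atoms: none
Why: Lewis-acid-assisted demethylation of an aryl methyl ether ortho to a phenol (chelation of aluminium by the two oxygens, methyl transfer to pyridine), a standard reaction of vanillin-type aldehydes.

Step 16
Reactants: 19 3-bromo-4,5-dihydroxybenzaldehyde
Product: 20 3-bromo-5-hydroxy-4-(methoxymethoxy)benzaldehyde
Conditions: CH3OCH2Cl (1.05 equiv), i-Pr2NEt (1.1 equiv), DMF, 0 °C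
Reagents that add atoms: chloro(methoxy)methane, COCCl
Why: Regioselective O-alkylation of a catechol aldehyde; with one equivalent of weak base only the markedly more acidic hydroxyl (para to the formyl group, ortho to bromine) is ionized, and the small, reactive electrophile alkylates that oxygen.

Step 17
Reactants: 20 3-bromo-5-hydroxy-4-(methoxymethoxy)benzaldehyde
Product: 21 3-bromo-5-(hydroxymethyl)-2-(methoxymethoxy)phenol
Conditions: NaBH4, MeOH, 0 °C
Reagents that add atoms: none
Why: Borohydride reduction of an aryl aldehyde; the aryl bromide and the acetal are inert.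

Step 18
Reactants: 21 3-bromo-5-(hydroxymethyl)-2-(methoxymethoxy)phenol
Product: 22 {[3-bromo-4-(methoxymethoxy)-5-{[tri(propan-2-yl)silyl]oxy}phenyl]methoxy}tri(propan-2-yl)silane
Conditions: i-Pr3SiCl (2.4 equiv), imidazole, DMF, rt
Reagents that add atoms: chlorotri(propan-2-yl)silane, CC(C)[Si](Cl)(C(C)C)C(C)C
Why: Silylation of a phenol and a primary benzylic alcohol; the bulky silyl groups tolerate organolithium, hydride-base and radical conditions and are removable by fluoride at the end.

Step 19
Reactants: 22 aryl bromide and 17 aldehyde
Product: 24 benzylic alcohol (C11 carbinol as a mixture of epimers; aryl with 2-OCH2OCH3, 3-OSi(i-Pr)3 and 5-CH2OSi(i-Pr)3; decalin as in 17), via 2-(methoxymethoxy)aryllithium 23 (not isolated)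
Conditions: 22 (1.4 equiv), n-BuLi (1.35 equiv), THF, −78 °C; then 17, −78 → 0 °C; aq. NH4Cl
Reagents that add atoms: none
Why: Bromine–lithium exchange, helped by the ortho acetal oxygen, followed by 1,2-addition of the aryllithium to a non-enolizable neopentyl aldehyde; the configuration at C11 is not controlled and is removed in step 21.

Step 20
Reactants: 24 benzylic alcohol
Product: 26 O-alkyl S-methyl xanthate of 24 (C11–OC(=S)SCH3), via sodium O-alkyl dithiocarbonate 25 (not isolated)
Conditions: NaH, imidazole (cat.), CS2, THF, 0 °C → rt; then CH3I
Reagents that add atoms: carbon disulfide, S=C=S; iodomethane, CI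
Why: Xanthate formation from the alkoxide, the first half of a Barton–McCombie deoxygenation; C11 has no β-hydrogen (C9 is quaternary), so thermal syn-elimination of the xanthate is impossible.

Step 21
Reactants: 26 xanthate
Product: 27 C11-methylene compound (aryl with 2-OCH2OCH3, 3-OSi(i-Pr)3 and 5-CH2OSi(i-Pr)3; exocyclic C4=CH2; 5β,8β,9β-trimethyl; 10α-H)
Conditions: n-Bu3SnH, AIBN (cat.), toluene, 110 °C
Reagents that add atoms: none
Why: Barton–McCombie radical deoxygenation; the benzylic C11 radical is held equatorial on C9, anti to C5 and far from the methylidene, so it should simply take hydrogen from the stannane, and the second benzylic C–O bond, which ionic or electron-transfer methods would endanger, is untouched.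

Step 22
Reactants: 27 methoxymethyl ether
Product: 29 phenol (free 2-OH flanked by the C11 arm and the 3-OSi(i-Pr)3 group; 5-CH2OSi(i-Pr)3; decalin unchanged), via aryl trimethylsilyl ether 28 (not isolated)
Conditions: Me3SiOTf, 2,2'-bipyridyl, CH3CN, 0 °C → rt; then H2O
Reagents that add atoms: none
Why: Chemoselective cleavage of an aromatic methoxymethyl ether by a silyl triflate buffered with bipyridyl (the acetal is converted to the aryl trimethylsilyl ether, which hydrolyses on aqueous work-up); the medium is non-acidic, so the bulky silyl ethers and the exocyclic alkene are expected to persist.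

Step 23
Reactants: 29 phenol
Product: 31 tetrabutylammonium aryl sulfate (2-OSO3− n-Bu4N+; 3-OSi(i-Pr)3; 5-CH2OSi(i-Pr)3), via pyridinium aryl sulfate 30 (not isolated)
Conditions: SO3·pyridine, pyridine, 50 °C; then aq. n-Bu4NOH, extraction into CH2Cl2
Reagents that add atoms: sulfur trioxide–pyridine complex, [O-]S(=O)(=O)[n+]1ccccc1; tetrabutylammonium hydroxide, CCCC[N+](CCCC)(CCCC)CCCC.[OH-]
Why: O-Sulfonation of the only free hydroxyl with a sulfur trioxide–amine complex; the bulky silyl group is favoured on the less hindered neighbouring oxygen, so silyl migration should not scramble the site, and the lipophilic tetrabutylammonium salt can be purified on silica.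

Step 24
Reactants: 31 tetrabutylammonium aryl sulfate
Product: 33 2-hydroxy-4-(hydroxymethyl)-6-{[(1R,2S,4aS,8aS)-1,2,4a-trimethyl-5-methylidenedecahydronaphthalen-1-yl]methyl}phenyl hydrogen sulfate, via tetrabutylammonium salt of the target 32 (not isolated)
Conditions: n-Bu4NF, THF, 0 °C → rt; then Dowex 50W-X8 (H+ form), MeOH–H2O, 0 °C
Reagents that add atoms: none
Why: Fluoride cleaves the aryl and benzylic silyl ethers while the sulfate monoester anion resists nucleophiles; brief cation exchange in the cold then gives the acid form without the heating in acid that would hydrolyse the sulfate or move the alkene.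

## Compound list

1 | cyclohex-2-en-1-one | O=C1C=CCCC1 | starting material
2 | 2,3-dibromocyclohexan-1-one | O=C1CCCC(Br)C1Br | intermediate
3 | 2-bromocyclohex-2-en-1-one | O=C1CCCC=C1Br | intermediate
4 | 6-bromo-1,4-dioxaspiro[4.5]dec-6-ene | BrC1=CCCCC12OCCO2 | intermediate
5 | 6-ethenyl-1,4-dioxaspiro[4.5]dec-6-ene | C=CC1=CCCCC12OCCO2 | intermediate
6 | (E)-2-methylbut-2-enal | C/C=C(\C)C=O | starting material
7 | (4a'S,5'R,6'S)-5',6'-dimethyl-3',4',4a',5',6',7'-hexahydro-2'H-spiro[1,3-dioxolane-2,1'-naphthalene]-5'-carbaldehyde (C4 dioxolane; C5=C6; 10α-H; 9β-CH3, 9α-CHO; 8β-CH3) | O1CCOC12CCC[C@H]3[C@](C)(C=O)[C@@H](C)CC=C23 | intermediate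
8 | primary alcohol from 7 (9α-CH2OH; C4 dioxolane; C5=C6; 10α-H; 8β,9β-dimethyl) | O1CCOC12CCC[C@H]3[C@](C)(CO)[C@@H](C)CC=C23 | intermediate
9 | triisopropylsilyl ether of 8 | O1CCOC12CCC[C@H]3[C@](C)(CO[Si](C(C)C)(C(C)C)C(C)C)[C@@H](C)CC=C23 | intermediate
10 | enone: C4 ketone conjugated with C5=C6; 10α-H; 8β,9β-dimethyl; 9α-[(triisopropylsilyloxy)methyl] | O=C1CCC[C@H]2[C@](C)(CO[Si](C(C)C)(C(C)C)C(C)C)[C@@H](C)CC=C12 | intermediate
11 | allylic alcohol: 4β-OH (4S); C5=C6; 10α-H; 8β,9β-dimethyl; 9α-[(triisopropylsilyloxy)methyl] | O[C@H]1CCC[C@H]2[C@](C)(CO[Si](C(C)C)(C(C)C)C(C)C)[C@@H](C)CC=C12 | intermediate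
12 | cyclopropyl carbinol: methylene bridging C5 and C6 on the β-face; 4β-OH; 10α-H; 8β,9β-dimethyl; 9α-[(triisopropylsilyloxy)methyl] | O[C@H]1CCC[C@H]2[C@](C)(CO[Si](C(C)C)(C(C)C)C(C)C)[C@@H](C)C[C@H]3C[C@@]123 | intermediate
13 | trans-decalinol: 4β-OH; 5β,8β,9β-trimethyl; 10α-H; 9α-[(triisopropylsilyloxy)methyl] | O[C@H]1CCC[C@H]2[C@](C)(CO[Si](C(C)C)(C(C)C)C(C)C)[C@@H](C)CC[C@]12C | intermediate
14 | C4 ketone: 5β,8β,9β-trimethyl; 10α-H; 9α-[(triisopropylsilyloxy)methyl] trans-decalin-4-one | O=C1CCC[C@H]2[C@](C)(CO[Si](C(C)C)(C(C)C)C(C)C)[C@@H](C)CC[C@]12C | intermediate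
15 | 4-methylidene-5β,8β,9β-trimethyl-9α-[(triisopropylsilyloxy)methyl]-trans-decalin (10α-H) | C=C1CCC[C@H]2[C@](C)(CO[Si](C(C)C)(C(C)C)C(C)C)[C@@H](C)CC[C@]12C | intermediate
16 | 4-methylidene-5β,8β,9β-trimethyl-trans-decalin-9α-ylmethanol (10α-H) | C=C1CCC[C@H]2[C@](C)(CO)[C@@H](C)CC[C@]12C | intermediate
17 | 4-methylidene-5β,8β,9β-trimethyl-trans-decalin-9α-carbaldehyde (10α-H) | C=C1CCC[C@H]2[C@](C)(C=O)[C@@H](C)CC[C@]12C | intermediate
18 | 3-bromo-4-hydroxy-5-methoxybenzaldehyde (5-bromovanillin) | COc1cc(C=O)cc(Br)c1O | starting material
19 | 3-bromo-4,5-dihydroxybenzaldehyde | Oc1cc(C=O)cc(Br)c1O | intermediate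
20 | 3-bromo-5-hydroxy-4-(methoxymethoxy)benzaldehyde | COCOc1c(O)cc(C=O)cc1Br | intermediate
21 | 3-bromo-5-(hydroxymethyl)-2-(methoxymethoxy)phenol | COCOc1c(O)cc(CO)cc1Br | intermediate
22 | {[3-bromo-4-(methoxymethoxy)-5-{[tri(propan-2-yl)silyl]oxy}phenyl]methoxy}tri(propan-2-yl)silane | COCOc1c(O[Si](C(C)C)(C(C)C)C(C)C)cc(CO[Si](C(C)C)(C(C)C)C(C)C)cc1Br | intermediate
23 | aryllithium from 22 (lithium in place of bromine) | COCOc1c(O[Si](C(C)C)(C(C)C)C(C)C)cc(CO[Si](C(C)C)(C(C)C)C(C)C)cc1[Li] | intermediate
24 | benzylic alcohol: C11(OH) joining C9 (α) of the 4-methylidene-5β,8β,9β-trimethyl-trans-decalin to the aryl ring (2-methoxymethoxy, 3-triisopropylsilyloxy, 5-(triisopropylsilyloxy)methyl); C11 epimers | C=C1CCC[C@H]2[C@](C)(C(O)c3cc(CO[Si](C(C)C)(C(C)C)C(C)C)cc(O[Si](C(C)C)(C(C)C)C(C)C)c3OCOC)[C@@H](C)CC[C@]12C | intermediate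
25 | sodium O-alkyl dithiocarbonate of 24 | C=C1CCC[C@H]2[C@](C)(C(OC(=S)[S-])c3cc(CO[Si](C(C)C)(C(C)C)C(C)C)cc(O[Si](C(C)C)(C(C)C)C(C)C)c3OCOC)[C@@H](C)CC[C@]12C.[Na+] | intermediate
26 | O-alkyl S-methyl xanthate of 24 | C=C1CCC[C@H]2[C@](C)(C(OC(=S)SC)c3cc(CO[Si](C(C)C)(C(C)C)C(C)C)cc(O[Si](C(C)C)(C(C)C)C(C)C)c3OCOC)[C@@H](C)CC[C@]12C | intermediate
27 | C11-methylene compound: aryl (2-methoxymethoxy, 3-triisopropylsilyloxy, 5-(triisopropylsilyloxy)methyl) on C11; decalin as in the target | C=C1CCC[C@H]2[C@](C)(Cc3cc(CO[Si](C(C)C)(C(C)C)C(C)C)cc(O[Si](C(C)C)(C(C)C)C(C)C)c3OCOC)[C@@H](C)CC[C@]12C | intermediate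
28 | aryl trimethylsilyl ether (trimethylsilyl in place of methoxymethyl in 27) | C=C1CCC[C@H]2[C@](C)(Cc3cc(CO[Si](C(C)C)(C(C)C)C(C)C)cc(O[Si](C(C)C)(C(C)C)C(C)C)c3O[Si](C)(C)C)[C@@H](C)CC[C@]12C | intermediate
29 | phenol: free hydroxyl next to the C11 arm; 3-triisopropylsilyloxy; 5-(triisopropylsilyloxy)methyl | C=C1CCC[C@H]2[C@](C)(Cc3cc(CO[Si](C(C)C)(C(C)C)C(C)C)cc(O[Si](C(C)C)(C(C)C)C(C)C)c3O)[C@@H](C)CC[C@]12C | intermediate
30 | pyridinium salt of the aryl sulfate of 29 | C=C1CCC[C@H]2[C@](C)(Cc3cc(CO[Si](C(C)C)(C(C)C)C(C)C)cc(O[Si](C(C)C)(C(C)C)C(C)C)c3OS(=O)(=O)[O-])[C@@H](C)CC[C@]12C.c1cc[nH+]cc1 | intermediate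
31 | tetrabutylammonium salt of the aryl sulfate of 29 | C=C1CCC[C@H]2[C@](C)(Cc3cc(CO[Si](C(C)C)(C(C)C)C(C)C)cc(O[Si](C(C)C)(C(C)C)C(C)C)c3OS(=O)(=O)[O-])[C@@H](C)CC[C@]12C.CCCC[N+](CCCC)(CCCC)CCCC | intermediate
32 | tetrabutylammonium salt of the target sulfate | C=C1CCC[C@H]2[C@](C)(Cc3cc(CO)cc(O)c3OS(=O)(=O)[O-])[C@@H](C)CC[C@]12C.CCCC[N+](CCCC)(CCCC)CCCC | intermediate
33 | 2-hydroxy-4-(hydroxymethyl)-6-{[(1R,2S,4aS,8aS)-1,2,4a-trimethyl-5-methylidenedecahydronaphthalen-1-yl]methyl}phenyl hydrogen sulfate | C=C1CCC[C@H]2[C@](C)(Cc3cc(CO)cc(O)c3OS(=O)(=O)O)[C@@H](C)CC[C@]12C | target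

## Step count and least certain steps

Total: 24 steps. Longest linear sequence: 20 steps (steps 1–14 and 19–24, from cyclohex-2-en-1-one); the arene branch (steps 15–18) joins at step 19.

Stereocentres: C8, C9 and C10 are set in step 4; C5 is set in step 9 and kept in step 10. The C4 and C11 carbinol centres are temporary and are removed in steps 11 and 21.

**Step 4 (key step).** Three things may go wrong. The acid catalyst may ionize the allylic ketal and polymerize the diene. The dioxolane oxygens may compete with the aldehyde for boron and weaken face discrimination. The endo α-methyl group passes under the dioxolane-bearing C5, which may erode the exo preference. The fallback gives up catalytic face control and resolves instead. Setting out from 5 and 6, a cycloaddition promoted by Me2AlCl (CH2Cl2, −78 °C) or run thermally (toluene, 110 °C, sealed vessel) should give the racemic exo aldehyde F1. NaBH4 in MeOH should give the racemic alcohol F2. Acylation with (1S)-camphanoyl chloride (pyridine, DMAP) should give two diastereomeric esters, the camphanate of 8 F3 and the camphanate of the enantiomeric alcohol F4, separable by chromatography or crystallization. K2CO3 in MeOH on F3 comes back to the route at 8.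

**Step 9.** Poor facial selectivity is the likely failure. The 4β-oxygen is equatorial and lies only slightly out of the alkene plane, while the α-face is the open one, so delivery to the β-face against the axial C9 methyl may be incomplete. The fallback replaces the zinc carbenoid by a covalently tethered carbon radical and bypasses steps 9 and 10. Setting out from 11, ClSi(CH3)2CH2Br with Et3N and DMAP in CH2Cl2 should give the (bromomethyl)dimethylsilyl ether F5. With n-Bu3SnH and AIBN in refluxing benzene, the silylmethyl radical should close 5-exo onto C5, forming a cis-fused five-membered ring on the face of the tethering oxygen; the C6 radical then takes hydrogen from the stannane to give the cyclic siloxane F6. Protodesilylation with KOt-Bu in DMSO–H2O cleaves the C–Si bond to the C5 methyl and comes back to the route at 13.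

**Step 16.** Imperfect regioselectivity is the risk: the more acidic hydroxyl is also the more hindered one (between bromine and the second hydroxyl), so some alkylation at the other oxygen or double alkylation may occur. The fallback reverses the order of protection so that the acetal has only one oxygen to go to. Setting out from 19, i-Pr3SiCl (1.05 equiv) and imidazole in DMF should place the bulky silyl group on the less hindered oxygen meta to bromine, the arrangement also favoured when silyl groups migrate between catechol oxygens, giving 3-bromo-4-hydroxy-5-(triisopropylsilyloxy)benzaldehyde F7. CH3OCH2Cl with i-Pr2NEt then gives 3-bromo-4-(methoxymethoxy)-5-(triisopropylsilyloxy)benzaldehyde F8, and NaBH4 gives the corresponding benzyl alcohol F9. Silylation with i-Pr3SiCl and imidazole comes back to the route at 22.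

**Step 22.** The acetal oxygen is flanked on both sides, so cleavage may be slow, and forcing it may cause loss of one or both silyl ethers. The fallback drops the demand for chemoselectivity and relies on steric differentiation afterwards. Setting out from 27, n-Bu4NF in THF should remove both silyl ethers to give the methoxymethyl ether diol F10. The acetal is then cleaved with nothing left to spare, using excess silyl triflate with bipyridyl (the hydroxyls are silylated transiently and freed on aqueous work-up) or ZnBr2 with n-PrSH in CH2Cl2, giving the triol F11. i-Pr3SiCl (2.1 equiv) and imidazole in DMF at 0 °C should silylate the primary alcohol and the unhindered phenol and leave the flanked phenol free, coming back to the route at 29.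

**Step 23.** Sulfonation of a phenol held between the C11 arm and a triisopropylsilyloxy group may be slow, and prolonged heating in pyridine invites silyl migration or loss. The fallback introduces the sulfate as a neutral, protected diester with a more reactive electrophile. Setting out from 29, NaH and 2,2,2-trichloroethyl chlorosulfate in THF at 0 °C should give the aryl 2,2,2-trichloroethyl sulfate F12, which can be purified on silica. HF·pyridine buffered with pyridine (THF, 0 °C) removes both silyl ethers to give the diol sulfate diester F13. Zn dust and HCO2NH4 in MeOH remove the trichloroethyl group reductively to give the ammonium salt of the target F14, and the acidic resin of step 24 comes back to the route at 33.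

## Further compounds

F1 | step 4 | racemic exo Diels–Alder aldehyde (7 and its enantiomer) | O1CCOC12CCC[C@H]3[C@](C)(C=O)[C@@H](C)CC=C23.O1CCOC12CCC[C@@H]3[C@@](C)(C=O)[C@H](C)CC=C23
F2 | step 4 | racemic primary alcohol (8 and its enantiomer) | O1CCOC12CCC[C@H]3[C@](C)(CO)[C@@H](C)CC=C23.O1CCOC12CCC[C@@H]3[C@@](C)(CO)[C@H](C)CC=C23
F3 | step 4 | (1S)-camphanate ester of 8 | O1CCOC12CCC[C@H]3[C@](C)(COC(=O)[C@@]45CC[C@@](C)(C(=O)O4)C5(C)C)[C@@H](C)CC=C23
F4 | step 4 | (1S)-camphanate ester of the enantiomer of 8 | O1CCOC12CCC[C@@H]3[C@@](C)(COC(=O)[C@@]45CC[C@@](C)(C(=O)O4)C5(C)C)[C@H](C)CC=C23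
F5 | step 9 | (bromomethyl)dimethylsilyl ether of 11 | BrC[Si](C)(C)O[C@H]1CCC[C@H]2[C@](C)(CO[Si](C(C)C)(C(C)C)C(C)C)[C@@H](C)CC=C12
F6 | step 9 | cyclic siloxane (O on C4β, Si(CH3)2, CH2 on C5β; C6 saturated; 10α-H) | O1[C@H]2CCC[C@H]3[C@](C)(CO[Si](C(C)C)(C(C)C)C(C)C)[C@@H](C)CC[C@]23C[Si]1(C)C
F7 | step 16 | 3-bromo-4-hydroxy-5-{[tri(propan-2-yl)silyl]oxy}benzaldehyde | Oc1c(O[Si](C(C)C)(C(C)C)C(C)C)cc(C=O)cc1Br
F8 | step 16 | 3-bromo-4-(methoxymethoxy)-5-{[tri(propan-2-yl)silyl]oxy}benzaldehyde | COCOc1c(O[Si](C(C)C)(C(C)C)C(C)C)cc(C=O)cc1Br
F9 | step 16 | [3-bromo-4-(methoxymethoxy)-5-{[tri(propan-2-yl)silyl]oxy}phenyl]methanol | COCOc1c(O[Si](C(C)C)(C(C)C)C(C)C)cc(CO)cc1Br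
F10 | step 22 | methoxymethyl ether diol (27 without its two silyl groups) | C=C1CCC[C@H]2[C@](C)(Cc3cc(CO)cc(O)c3OCOC)[C@@H](C)CC[C@]12C
F11 | step 22 | triol (the target without its sulfate) | C=C1CCC[C@H]2[C@](C)(Cc3cc(CO)cc(O)c3O)[C@@H](C)CC[C@]12C
F12 | step 23 | aryl 2,2,2-trichloroethyl sulfate of 29 | C=C1CCC[C@H]2[C@](C)(Cc3cc(CO[Si](C(C)C)(C(C)C)C(C)C)cc(O[Si](C(C)C)(C(C)C)C(C)C)c3OS(=O)(=O)OCC(Cl)(Cl)Cl)[C@@H](C)CC[C@]12C
F13 | step 23 | aryl 2,2,2-trichloroethyl sulfate with free phenol and free hydroxymethyl | C=C1CCC[C@H]2[C@](C)(Cc3cc(CO)cc(O)c3OS(=O)(=O)OCC(Cl)(Cl)Cl)[C@@H](C)CC[C@]12C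
F14 | step 23 | ammonium salt of the target sulfate | C=C1CCC[C@H]2[C@](C)(Cc3cc(CO)cc(O)c3OS(=O)(=O)[O-])[C@@H](C)CC[C@]12C.[NH4+]
A1 | alternative 1 | decalin of the target with the arene protected as benzylic and phenolic triisopropylsilyl ethers and a 4-methoxybenzyl ether on the flanked phenol | C=C1CCC[C@H]2[C@](C)(Cc3cc(CO[Si](C(C)C)(C(C)C)C(C)C)cc(O[Si](C(C)C)(C(C)C)C(C)C)c3OCc3ccc(OC)cc3)[C@@H](C)CC[C@]12C
A2 | alternative 2 | rearranged 4-methylidene decalin with the arene protected as benzylic and phenolic pivalates and an acetate on the flanked phenol | C=C1CCC[C@H]2[C@](C)(Cc3cc(COC(=O)C(C)(C)C)cc(OC(=O)C(C)(C)C)c3OC(C)=O)[C@@H](C)CC[C@]12C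
A3 | alternative 3 | trans-octalin with C9 formyl and methyl, C8 tert-butyldimethylsilyl ether, C6=C7 alkene, C5 methyl and C4 4-methoxybenzyl ether | COc1ccc(CO[C@H]2CCC[C@H]3[C@](C)(C=O)[C@H](O[Si](C)(C)C(C)(C)C)C=C[C@]23C)cc1
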